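## The problem

Compound 22 is (2R)-5,7,4'-trihydroxy-6,3',5'-triprenylflavanone (prenyl = 3-methylbut-2-en-1-yl). Aromatic ring A is fused to the dihydropyranone ring C, and ring B is attached at C2.

- C2 is the only stereocentre, so no other centre can direct it. It has to be set by a catalyst and then carried unchanged to the end.
- C2 is fragile. It is benzylic, its oxygen O1 lies β to the C4 ketone, and the 4'-oxygen is para to it. Base opens ring C to the chalcone, and ionising acid breaks C2–O1. Both erase the configuration.
- Ring A is a phloroglucinol whose single C-prenyl group must sit at C6 and not at C8. Substitution on a finished 5,7-dioxygenated chromanone does not make this choice cleanly.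
- The three prenyl groups each lie ortho to a phenolic oxygen. They exclude hydrogenolysis, strong Lewis acids and hot protic acid (cyclisation to dimethylchromans), and they limit electrophilic oxidants.
- The enabling feature appears when the C4–C4a bond is cut. Ring A then becomes a 3,5-dioxygenated 4-prenylphenyl ether in which O1 is para to the prenyl-bearing carbon (the future C6). A mirror plane runs through O1 and that carbon, so the two free ortho carbons (future C4a and C8) are equivalent. Acylation at either gives the same 6-prenyl chromanone, and the C6/C8 problem disappears.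

## Retrosynthesis

**22 to 21 (protecting groups).** The last operation removes two methoxymethyl (MOM) ethers at O5 and O7 and a tert-butyl carbonate at O4' from 21. MOM is chosen because it directs the metalation that places the ring A prenyl group and leaves in dilute acid. The 4'-oxygen carries an electron-withdrawing acyl-type group so that ring B does not stabilise a benzylic cation at C2 during ring closure. A simple acetate would have the same electronic effect but would not survive the aryloxide and alkoxide of the etherification or the peroxide work-up of the hydroboration. The tert-butyl carbonate is shielded by its own bulk and the two ortho prenyl groups, and it leaves with the MOM groups in one acid step.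

**21 to 19 (C4–C4a, ring C).** Cutting the aryl ketone bond gives the (3R)-3-aryloxy-3-arylpropanoic acid 19. The neighbouring cuts are worse. Cutting O1–C2 leads back to a chalcone and an oxa-Michael closure with weak stereocontrol. Cutting C2–C1' requires a conjugate arylation onto a chromone that already has the C6/C8 issue. The C4–C4a cut removes the regiochemical problem through the symmetry of the ring A ether and leaves C2 untouched. The forward reaction is an intramolecular Friedel–Crafts acylation through the mixed anhydride 20, mild enough for three prenyl groups and two MOM ethers.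

**19 to 17 to 15 (oxidation level of C4).** The carboxyl carbon is traced back to the terminal carbon of a vinyl group. Acid 19 comes from primary alcohol 17, and 17 from anti-Markovnikov hydration of the branched allyl aryl ether 15. No C–C bond is formed; this only adjusts C3 and C4. The forward reactions must select one monosubstituted alkene beside three trisubstituted ones (9-BBN) and oxidise a primary alcohol without touching ring A.

**15 to 7 and 13 (C2–O1, the stereocentre).** The ether bond is cut between O1 and the allylic carbon, giving phenol 7 (used as its lithium salt 14) and cinnamyl carbonate 13. This cut divides the molecule into its two aromatic halves. It creates C2 in an iridium-catalysed allylic etherification, a reaction class that gives the branched ether of cinnamyl carbonates with high enantioselectivity. A Mitsunobu inversion of a benzylic alcohol would be the neighbouring choice; it is kept as the fallback because benzylic substrates risk partial ionisation. The forward reaction needs O- rather than C-allylation of the aryloxide and the correct ligand antipode.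

**7 to 6, 3, 2 and 1 (ring A prenyl).** The C6–CH2 bond is cut. In the silyl ether 3 the carbon between the two MOM-oxy groups is the most acidic site, so lithiation (aryllithium 5) and allylation with prenyl bromide 4 give 6 and, after desilylation, 7. Bis-ether 2 comes from phloroglucinol 1. Every intermediate keeps the mirror plane, so no regioisomer can arise.

**13 to 12, 11, 9 and 10, and 9 to 8 and 4 (ring B).** Double acylation of diol 12 with Boc2O gives 13. Alcohol 12 is the reduction product of cinnamate 11. Cutting the aryl–vinyl bond of 11 gives iodide 9 and methyl acrylate 10 (Mizoroki–Heck). Iodide 9 comes from 4-iodophenol 8 by double ortho-C-prenylation with 4. The para-iodine blocks the para position and is the handle for the Heck reaction.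

## Roads not taken

**Alternative 1: triple prenylation of a trihalogenated flavanone.**
- Cut and key step: the three aryl–CH2 bonds (C6–C1'' and both ring B prenyl bonds) are cut. The trihalide A2, with the C2 stereocentre and all rings in place, is coupled three times with the prenylstannane A3 under zerovalent palladium catalysis to give A1.
- Merits: the prenyl groups enter last, so no earlier step has to spare them. In this respect it is better than the chosen plan, which carries them through nine steps. Halogens are robust placeholders, and one reagent installs all three groups.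
- Weak points:
  - The C6/C8 problem is only moved. A2 needs iodine at C6 of a 5,7-dioxygenated chromanone, and electrophilic iodination of that ring is not reliably C6-selective.
  - Three hindered couplings must all succeed in one flask (C6 lies between two oxygens; the ring B bromides are ortho to a MOM-oxy group).
  - Each coupling must transfer the unbranched terminus of the allyl tin reagent.
  - Prolonged heating of a 5-hydroxyflavanone invites ring opening and racemisation.
  - The key step does not create C2, so a separate asymmetric step is still needed.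
- Comparison: the chosen plan accepts prenyl-compatible reagents throughout. In return the symmetry of the ring A ether fixes C6, C2 comes from one catalytic step, and no step needs threefold success.

**Alternative 2: enantioselective carbenoid insertion into the benzylic ether C–H bond.**
- Cut and key step: C2–C3 is cut. The diazoketone A5 is decomposed by a chiral dirhodium catalyst, and the carbenoid carbon inserts into one enantiotopic O–CH2–aryl hydrogen. This forms ring C and the C2 stereocentre together and gives A4.
- Merits: it is the most direct of the four plans, since ring and stereocentre come from an achiral benzyl ether in one catalytic step. The silyl ethers of A4 leave with fluoride, so the end game avoids acid beside prenyl groups. In both respects it is better than the chosen plan.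
- Weak points:
  - An electrophilic carbenoid meets three electron-rich trisubstituted alkenes (cyclopropanation) and ring B (aromatic cycloaddition).
  - The ether oxygen can form an oxonium ylide, and a 1,2-benzyl shift then contracts the ring.
  - Six-membered insertion is less favoured than five-membered, and enantioselectivity in this insertion class is usually moderate.
  - A5 requires benzylation of one particular ortho oxygen of a 3-prenyl-2,4,6-trioxygenated benzoyl unit, so the C6/C8 question returns.
- Comparison: the chosen plan spends more steps. It sets against this an etherification class with dependable enantioselectivity and a ring closure whose regiochemistry needs no control.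

**Alternative 3: ring A by Claisen cyclisation on a chiral dihydropyranone.**
- Cut and key step: C4a–C5 is cut, so ring A is built last. The dihydropyranone A7, which carries a prenylated β-keto ester side chain, is treated with a magnesium alkoxide. The extended enolate attacks the ester through C4a, and ring A closes and aromatises to A6.
- Merits: the prenyl position is fixed by the carbon chain, which matches the symmetry argument of the chosen plan. The ring A phenols are formed free, so no ring A protecting groups are needed; here it is better than the chosen plan. The stereocentre could come from an asymmetric hetero-Diels–Alder reaction.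
- Weak points:
  - A7 is a sensitive tricarbonyl compound that needs several C–C bond formations on a base-labile 2-aryldihydropyranone.
  - The enolate that must acylate can also expel O1 (retro-oxa-Michael), which erases C2.
  - O-acylation and aldol closures compete.
  - A6 is formed as a free 5,7-dihydroxyflavanone in base, where ring–chain equilibration racemises it.
- Comparison: the chosen plan pays with MOM protection and removal. It keeps C2 away from strong base throughout and uses only established reaction classes.

Key step: step 12

Assumption: the (Ra,Rc,Rc) antipode of the binaphthyl bis(1-phenylethyl)phosphoramidite is taken to give the (R) ether 15, by analogy with this catalyst family on cinnamyl carbonates; the sense is to be confirmed on the first coupling, and the enantiomeric ligand is used if it is opposite.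

## Route

Step 1
Reactants: 1 phloroglucinol (benzene-1,3,5-triol)
Product: 2 3,5-bis(methoxymethoxy)phenol
Conditions: MOMCl (2.1 equiv), i-Pr2NEt, CH2Cl2–DMF, 0 °C → rt; chromatography
Reagents that add atoms: chloromethyl methyl ether (MOMCl), COCCl
Why: O-alkylation of the phenol with the chloromethyl ether. The bis-ether is the main component of the statistical mixture and is separated; the threefold symmetry of 1 allows only one bis-ether.

Step 2
Reactants: 2 3,5-bis(methoxymethoxy)phenol
Product: 3 [3,5-bis(methoxymethoxy)phenoxy]tri(propan-2-yl)silane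
Conditions: TIPSCl, imidazole, DMF, rt
Reagents that add atoms: chlorotri(propan-2-yl)silane (TIPSCl), CC(C)[Si](Cl)(C(C)C)C(C)C
Why: Silylation of the remaining phenol. The bulky, non-coordinating silyl ether removes the acidic proton before lithiation and shields the two carbons next to it.

Step 3
Reactants: 3 [3,5-bis(methoxymethoxy)phenoxy]tri(propan-2-yl)silane, 4 prenyl bromide (1-bromo-3-methylbut-2-ene)
Product: 6 [3,5-bis(methoxymethoxy)-4-(3-methylbut-2-en-1-yl)phenoxy]tri(propan-2-yl)silane, via aryllithium 5 (not isolated)
Conditions: n-BuLi, THF, 0 °C; then CuI (10 mol%), 4, −78 °C → rt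
Reagents that add atoms: none
Why: Directed ortho-metalation. The carbon between the two MOM-oxy groups is doubly coordinated and is lithiated selectively, and copper-catalysed SN2 allylation with prenyl bromide gives the unbranched prenyl arene.

Step 4
Reactants: 6 [3,5-bis(methoxymethoxy)-4-(3-methylbut-2-en-1-yl)phenoxy]tri(propan-2-yl)silane
Product: 7 3,5-bis(methoxymethoxy)-4-(3-methylbut-2-en-1-yl)phenol
Conditions: Bu4NF, THF, 0 °C; aq. NH4Cl
Reagents that add atoms: none
Why: Fluoride cleavage of the aryl silyl ether; the MOM ethers and the alkene are inert.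

Step 5
Reactants: 8 4-iodophenol, 4 prenyl bromide (1-bromo-3-methylbut-2-ene)
Product: 9 4-iodo-2,6-bis(3-methylbut-2-en-1-yl)phenol
Conditions: 4 (2.5 equiv), aq. NaOH, rt
Reagents that add atoms: none
Why: ortho-C-alkylation of the ambident phenoxide. In water the oxygen is hydrogen-bonded, so alkylation goes to the ortho carbons, and the para position is blocked by iodine; this is an established transformation of para-halophenols.

Step 6
Reactants: 9 4-iodo-2,6-bis(3-methylbut-2-en-1-yl)phenol, 10 methyl acrylate (methyl prop-2-enoate)
Product: 11 methyl (2E)-3-[4-hydroxy-3,5-bis(3-methylbut-2-en-1-yl)phenyl]prop-2-enoate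
Conditions: Pd(OAc)2 (5 mol%), P(o-tol)3, Et3N, DMF, 90 °C
Reagents that add atoms: none
Why: Mizoroki–Heck reaction at the aryl iodide. Syn insertion and β-hydride elimination give the E-cinnamate; the trisubstituted prenyl alkenes do not insert and the free phenol is tolerated.

Step 7
Reactants: 11 methyl (2E)-3-[4-hydroxy-3,5-bis(3-methylbut-2-en-1-yl)phenyl]prop-2-enoate
Product: 12 4-[(1E)-3-hydroxyprop-1-en-1-yl]-2,6-bis(3-methylbut-2-en-1-yl)phenol
Conditions: i-Bu2AlH (3.5 equiv), CH2Cl2, −78 → 0 °C; aq. potassium sodium tartrate
Reagents that add atoms: none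
Why: 1,2-Reduction of the unsaturated ester to the allylic alcohol by the aluminium hydride (one equivalent is consumed by the phenol); the alkene geometry is kept.

Step 8
Reactants: 12 4-[(1E)-3-hydroxyprop-1-en-1-yl]-2,6-bis(3-methylbut-2-en-1-yl)phenol
Product: 13 tert-butyl (2E)-3-{4-[(tert-butoxycarbonyl)oxy]-3,5-bis(3-methylbut-2-en-1-yl)phenyl}prop-2-en-1-yl carbonate
Conditions: Boc2O (2.6 equiv), DMAP (0.2 equiv), CH2Cl2, 0 °C → rt
Reagents that add atoms: di-tert-butyl dicarbonate (Boc2O), CC(C)(C)OC(=O)OC(=O)OC(C)(C)C
Why: DMAP-catalysed acylation of both hydroxyl groups. One reagent installs the allylic leaving group and the electron-withdrawing, acid-removable protection of the ring B phenol.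

Step 9
Reactants: 7 3,5-bis(methoxymethoxy)-4-(3-methylbut-2-en-1-yl)phenol, 13 tert-butyl (2E)-3-{4-[(tert-butoxycarbonyl)oxy]-3,5-bis(3-methylbut-2-en-1-yl)phenyl}prop-2-en-1-yl carbonate
Product: 15 tert-butyl 4-{(1R)-1-[3,5-bis(methoxymethoxy)-4-(3-methylbut-2-en-1-yl)phenoxy]prop-2-en-1-yl}-2,6-bis(3-methylbut-2-en-1-yl)phenyl carbonate, via lithium aryloxide 14 (not isolated)
Conditions: 7 (1.3 equiv), n-BuLi, THF, −78 → 0 °C; then 13, [Ir(cod)Cl]2 (2 mol%), (Ra,Rc,Rc)-binaphthyl bis(1-phenylethyl)phosphoramidite (4 mol%, pre-activated with n-PrNH2), THF, rt → 50 °C; aq. NH4Cl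
Reagents that add atoms: none
Why: Iridium-catalysed asymmetric allylic etherification. The cyclometalated iridium–phosphoramidite complex ionises the allylic carbonate, and the aryloxide attacks the aryl-substituted allyl terminus on the face left open by the ligand, so the branched ether forms and C2 is set as R by catalyst control. The aryl carbonate is shielded against acyl transfer by its tert-butyl group and two ortho prenyl groups.

Step 10
Reactants: 15 tert-butyl 4-{(1R)-1-[3,5-bis(methoxymethoxy)-4-(3-methylbut-2-en-1-yl)phenoxy]prop-2-en-1-yl}-2,6-bis(3-methylbut-2-en-1-yl)phenyl carbonate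
Product: 17 tert-butyl 4-{(1R)-1-[3,5-bis(methoxymethoxy)-4-(3-methylbut-2-en-1-yl)phenoxy]-3-hydroxypropyl}-2,6-bis(3-methylbut-2-en-1-yl)phenyl carbonate, via B-alkyl-9-BBN borane 16 (not isolated)
Conditions: 9-BBN (1.5 equiv), THF, 0 °C → rt; then NaBO3·4H2O, H2O, rt
Reagents that add atoms: sodium perborate tetrahydrate (NaBO3·4H2O), [Na+].[Na+].O[B-]1(O)OO[B-](O)(O)OO1.O.O.O.O.O.O
Why: Hydroboration–oxidation. 9-BBN adds to the monosubstituted vinyl group far faster than to the three trisubstituted prenyl alkenes and places boron on the terminal carbon. Perborate oxidises the C–B bond mildly enough to spare the carbonate, and the stereocentre is not involved.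

Step 11
Reactants: 17 tert-butyl 4-{(1R)-1-[3,5-bis(methoxymethoxy)-4-(3-methylbut-2-en-1-yl)phenoxy]-3-hydroxypropyl}-2,6-bis(3-methylbut-2-en-1-yl)phenyl carbonate
Product: 19 (3R)-3-[3,5-bis(methoxymethoxy)-4-(3-methylbut-2-en-1-yl)phenoxy]-3-{4-[(tert-butoxycarbonyl)oxy]-3,5-bis(3-methylbut-2-en-1-yl)phenyl}propanoic acid, via aldehyde 18 (not isolated)
Conditions: TEMPO (0.2 equiv), PhI(OAc)2 (2.2 equiv), MeCN–H2O (1:1), rt
Reagents that add atoms: water, O
Why: Oxoammonium-catalysed oxidation of the primary alcohol to the aldehyde and, through its hydrate, to the acid. The medium is chlorine-free and near neutral, so the prenyl groups, the MOM ethers and ring A should be left alone and the β-aryloxy aldehyde should not eliminate.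

Step 12
Reactants: 19 (3R)-3-[3,5-bis(methoxymethoxy)-4-(3-methylbut-2-en-1-yl)phenoxy]-3-{4-[(tert-butoxycarbonyl)oxy]-3,5-bis(3-methylbut-2-en-1-yl)phenyl}propanoic acid
Product: 21 tert-butyl 4-[(2R)-5,7-bis(methoxymethoxy)-6-(3-methylbut-2-en-1-yl)-4-oxo-3,4-dihydro-2H-chromen-2-yl]-2,6-bis(3-methylbut-2-en-1-yl)phenyl carbonate, via mixed trifluoroacetic anhydride 20 (not isolated)
Conditions: (CF3CO)2O (1.2 equiv), CH2Cl2 (0.02 M), −20 → 0 °C; cold aq. NaHCO3
Reagents that add atoms: none
Why: Trifluoroacetic anhydride converts acid 19 into the mixed anhydride 20, whose acyl carbon (the future C4), activated by the CF3CO2H released, is attacked by the ring A carbon that is ortho to O1, ortho to one MOM-oxy group and para to the other; loss of the proton from the Wheland intermediate restores ring A and gives 21. This is the classical intramolecular Friedel–Crafts acylation of 3-aryloxypropanoic acids to chroman-4-ones, run with the mildest common activator. Ring C closes in a 6-exo-trig mode, the carbonyl oxygen staying outside the new ring. No stereocentre is formed; C2 is a spectator and keeps its R configuration because the C2–O1 bond is not broken. The selectivity needed is chemoselectivity: C-acylation must outrun ionisation of the benzylic C2–O1 bond, protonation of the three prenyl alkenes, loss of MOM groups and intermolecular trifluoroacetylation of ring A. The substrate secures this by the threefold oxygen activation of the attacked carbon, which should allow reaction at or below 0 °C, by the electron-withdrawing tert-butyl carbonate on ring B, which destabilises a benzylic cation, and by high dilution with near-stoichiometric anhydride. Regioselectivity needs no control, because the two ortho carbons are related by the mirror plane through O1 and the prenyl-bearing carbon and give the same 6-prenyl product.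

Step 13
Reactants: 21 tert-butyl 4-[(2R)-5,7-bis(methoxymethoxy)-6-(3-methylbut-2-en-1-yl)-4-oxo-3,4-dihydro-2H-chromen-2-yl]-2,6-bis(3-methylbut-2-en-1-yl)phenyl carbonate
Product: 22 (2R)-5,7-dihydroxy-2-[4-hydroxy-3,5-bis(3-methylbut-2-en-1-yl)phenyl]-6-(3-methylbut-2-en-1-yl)-2,3-dihydro-4H-chromen-4-one
Conditions: 3 M aq. HCl, MeOH, rt
Reagents that add atoms: none
Why: Acid solvolysis. Both MOM acetals are cleaved to the phenols, and the tert-butyl carbonate loses 2-methylpropene and CO2 in the same medium. At room temperature, cyclisation of the prenyl groups onto the new phenols and opening of ring C should be slow, so C2 stays R.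

## Compound list

1 | phloroglucinol (benzene-1,3,5-triol) | Oc1cc(O)cc(O)c1 | starting material
2 | 3,5-bis(methoxymethoxy)phenol | COCOc1cc(O)cc(OCOC)c1 | intermediate
3 | [3,5-bis(methoxymethoxy)phenoxy]tri(propan-2-yl)silane | COCOc1cc(O[Si](C(C)C)(C(C)C)C(C)C)cc(OCOC)c1 | intermediate
4 | prenyl bromide (1-bromo-3-methylbut-2-ene) | CC(C)=CCBr | starting material
5 | {2,6-bis(methoxymethoxy)-4-[tri(propan-2-yl)silyloxy]phenyl}lithium | COCOc1cc(O[Si](C(C)C)(C(C)C)C(C)C)cc(OCOC)c1[Li] | intermediate (not isolated)
6 | [3,5-bis(methoxymethoxy)-4-(3-methylbut-2-en-1-yl)phenoxy]tri(propan-2-yl)silane | COCOc1cc(O[Si](C(C)C)(C(C)C)C(C)C)cc(OCOC)c1CC=C(C)C | intermediate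
7 | 3,5-bis(methoxymethoxy)-4-(3-methylbut-2-en-1-yl)phenol | COCOc1cc(O)cc(OCOC)c1CC=C(C)C | intermediate
8 | 4-iodophenol | Oc1ccc(I)cc1 | starting material
9 | 4-iodo-2,6-bis(3-methylbut-2-en-1-yl)phenol | CC(C)=CCc1cc(I)cc(CC=C(C)C)c1O | intermediate
10 | methyl acrylate (methyl prop-2-enoate) | C=CC(=O)OC | starting material
11 | methyl (2E)-3-[4-hydroxy-3,5-bis(3-methylbut-2-en-1-yl)phenyl]prop-2-enoate | CC(C)=CCc1cc(/C=C/C(=O)OC)cc(CC=C(C)C)c1O | intermediate
12 | 4-[(1E)-3-hydroxyprop-1-en-1-yl]-2,6-bis(3-methylbut-2-en-1-yl)phenol | CC(C)=CCc1cc(/C=C/CO)cc(CC=C(C)C)c1O | intermediate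
13 | tert-butyl (2E)-3-{4-[(tert-butoxycarbonyl)oxy]-3,5-bis(3-methylbut-2-en-1-yl)phenyl}prop-2-en-1-yl carbonate | CC(C)=CCc1cc(/C=C/COC(=O)OC(C)(C)C)cc(CC=C(C)C)c1OC(=O)OC(C)(C)C | intermediate
14 | lithium 3,5-bis(methoxymethoxy)-4-(3-methylbut-2-en-1-yl)phenolate | COCOc1cc([O-])cc(OCOC)c1CC=C(C)C.[Li+] | intermediate (not isolated)
15 | tert-butyl 4-{(1R)-1-[3,5-bis(methoxymethoxy)-4-(3-methylbut-2-en-1-yl)phenoxy]prop-2-en-1-yl}-2,6-bis(3-methylbut-2-en-1-yl)phenyl carbonate | CC(C)=CCc1cc([C@H](Oc2cc(OCOC)c(CC=C(C)C)c(OCOC)c2)C=C)cc(CC=C(C)C)c1OC(=O)OC(C)(C)C | intermediate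
16 | tert-butyl 4-{(1R)-1-[3,5-bis(methoxymethoxy)-4-(3-methylbut-2-en-1-yl)phenoxy]-3-(9-borabicyclo[3.3.1]nonan-9-yl)propyl}-2,6-bis(3-methylbut-2-en-1-yl)phenyl carbonate | CC(C)=CCc1cc([C@H](Oc2cc(OCOC)c(CC=C(C)C)c(OCOC)c2)CCB2C3CCCC2CCC3)cc(CC=C(C)C)c1OC(=O)OC(C)(C)C | intermediate (not isolated)
17 | tert-butyl 4-{(1R)-1-[3,5-bis(methoxymethoxy)-4-(3-methylbut-2-en-1-yl)phenoxy]-3-hydroxypropyl}-2,6-bis(3-methylbut-2-en-1-yl)phenyl carbonate | CC(C)=CCc1cc([C@H](Oc2cc(OCOC)c(CC=C(C)C)c(OCOC)c2)CCO)cc(CC=C(C)C)c1OC(=O)OC(C)(C)C | intermediate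
18 | tert-butyl 4-{(1R)-1-[3,5-bis(methoxymethoxy)-4-(3-methylbut-2-en-1-yl)phenoxy]-3-oxopropyl}-2,6-bis(3-methylbut-2-en-1-yl)phenyl carbonate | CC(C)=CCc1cc([C@H](Oc2cc(OCOC)c(CC=C(C)C)c(OCOC)c2)CC=O)cc(CC=C(C)C)c1OC(=O)OC(C)(C)C | intermediate (not isolated)
19 | (3R)-3-[3,5-bis(methoxymethoxy)-4-(3-methylbut-2-en-1-yl)phenoxy]-3-{4-[(tert-butoxycarbonyl)oxy]-3,5-bis(3-methylbut-2-en-1-yl)phenyl}propanoic acid | CC(C)=CCc1cc([C@H](Oc2cc(OCOC)c(CC=C(C)C)c(OCOC)c2)CC(=O)O)cc(CC=C(C)C)c1OC(=O)OC(C)(C)C | intermediate
20 | (3R)-3-[3,5-bis(methoxymethoxy)-4-(3-methylbut-2-en-1-yl)phenoxy]-3-{4-[(tert-butoxycarbonyl)oxy]-3,5-bis(3-methylbut-2-en-1-yl)phenyl}propanoic trifluoroacetic anhydride | CC(C)=CCc1cc([C@H](Oc2cc(OCOC)c(CC=C(C)C)c(OCOC)c2)CC(=O)OC(=O)C(F)(F)F)cc(CC=C(C)C)c1OC(=O)OC(C)(C)C | intermediate (not isolated)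
21 | tert-butyl 4-[(2R)-5,7-bis(methoxymethoxy)-6-(3-methylbut-2-en-1-yl)-4-oxo-3,4-dihydro-2H-chromen-2-yl]-2,6-bis(3-methylbut-2-en-1-yl)phenyl carbonate | CC(C)=CCc1cc([C@H]2CC(=O)c3c(cc(OCOC)c(CC=C(C)C)c3OCOC)O2)cc(CC=C(C)C)c1OC(=O)OC(C)(C)C | intermediate
22 | (2R)-5,7-dihydroxy-2-[4-hydroxy-3,5-bis(3-methylbut-2-en-1-yl)phenyl]-6-(3-methylbut-2-en-1-yl)-2,3-dihydro-4H-chromen-4-one | CC(C)=CCc1cc([C@H]2CC(=O)c3c(cc(O)c(CC=C(C)C)c3O)O2)cc(CC=C(C)C)c1O | target

## Step count and least certain steps

Total: 13 steps. Longest linear sequence: 9 steps (steps 1–4 or steps 5–8, followed by steps 9–13).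

**Step 12 (key step).**
- Risk: the trifluoroacetic acid released may strip MOM groups or protonate prenyl alkenes before ring closure is complete. Intermolecular trifluoroacetylation of the very electron-rich ring A, or acid-promoted departure of the aryloxide from C2, may compete. Partial loss of the MOM group at O5 after closure would be harmless, since step 13 removes it.
- Fallback: a buffered, aprotic acylation. Setting out from 19, condensation with dimethylamine (carbodiimide coupling) would give the N,N-dimethylamide F1. Activation with (CF3SO2)2O and 2-fluoropyridine in CH2Cl2 at −78 → 0 °C generates an O-triflyliminium or keteniminium ion, which the same ring A carbon attacks in an intramolecular Vilsmeier–Haack-type reaction to give the cyclic iminium triflate F2. Hydrolysis with aq. NaHCO3 returns to the route at 21.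

**Step 9.**
- Risk: C-allylation of the ambident, phloroglucinol-type aryloxide instead of O-allylation; transfer or cleavage of the aryl carbonate by aryloxide or tert-butoxide; erosion of enantiomeric purity and of the branched-to-linear ratio through re-ionisation of the product; an unexpected sense of induction.
- Fallback: carry the carboxyl carbon from the start and form C2–O1 by inversion. Setting out from 11, Boc2O and DMAP would give the aryl carbonate F3. Copper-catalysed enantioselective β-borylation (CuCl, NaOt-Bu, a chiral ferrocenyl bisphosphine, bis(pinacolato)diboron, MeOH, THF) gives the (3S)-boronate F4, and NaBO3·4H2O oxidation gives the (3S)-β-hydroxy ester F5. A Mitsunobu reaction with phenol 7 (PPh3, diisopropyl azodicarboxylate, toluene, 0 °C) inverts the centre to the (3R)-aryloxy ester F6. Cleavage of the methyl ester with Me3SnOH in 1,2-dichloroethane returns to the route at 19, so steps 7–11 are bypassed.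

**Step 13.**
- Risk: acid-catalysed cyclisation of a prenyl group onto a freshly liberated ortho-phenol (chroman formation), and partial epimerisation at C2 through reversible opening of ring C if the medium is too strong or the exposure too long.
- Fallback: deprotection by silyl transfer, so that free phenols and acid never coexist. Setting out from 21, excess Me3SiOSO2CF3 with 2,2'-bipyridyl in MeCN at 0 °C → rt exchanges the aryl MOM ethers for trimethylsilyl ethers and converts the tert-butyl carbonate into the silyl carbonate, giving the persilylated flavanone F7. Addition of water hydrolyses the silyl ethers, the silyl carbonate loses CO2, and the route is rejoined at 22.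

**Step 11.**
- Risk: attack of the oxoammonium salt or of the trivalent iodine oxidant on ring A or on a prenyl alkene, and β-elimination of the aryloxide from aldehyde 18 if it accumulates.
- Fallback: separate the two oxidation levels and change the oxidant class. Setting out from 17, Dess–Martin oxidation (buffered with NaHCO3) gives aldehyde 18, which is isolated. A Lindgren–Pinnick oxidation (NaClO2, NaH2PO4, large excess of 2-methylbut-2-ene, t-BuOH–H2O, 0 °C) then returns to the route at 19. This fallback makes no compound outside the list (F0).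

**Step 5.**
- Risk: competing O-alkylation and incomplete or excessive C-alkylation, so that the diprenylphenol has to be separated from a mixture and throughput is low.
- Fallback: place both prenyl groups by cross-coupling. Setting out from 8, bromination (Br2, AcOH) gives 2,6-dibromo-4-iodophenol F8. A Mizoroki–Heck reaction with 10 at the more reactive carbon–iodine bond (Pd(OAc)2, Et3N, DMF, 70 °C) gives the dibromocinnamate F9. A double Suzuki–Miyaura coupling with 3-methylbut-2-enylboronic acid pinacol ester, under ligand control for the unbranched isomer (Pd(OAc)2, a bulky biarylphosphine, K3PO4, THF–H2O), returns to the route at 11, so step 6 is bypassed as well.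

## Further compounds

F1 | step 12 | tert-butyl 4-{(1R)-1-[3,5-bis(methoxymethoxy)-4-(3-methylbut-2-en-1-yl)phenoxy]-3-(dimethylamino)-3-oxopropyl}-2,6-bis(3-methylbut-2-en-1-yl)phenyl carbonate | CC(C)=CCc1cc([C@H](Oc2cc(OCOC)c(CC=C(C)C)c(OCOC)c2)CC(=O)N(C)C)cc(CC=C(C)C)c1OC(=O)OC(C)(C)C
F2 | step 12 | N-{(2R)-2-{4-[(tert-butoxycarbonyl)oxy]-3,5-bis(3-methylbut-2-en-1-yl)phenyl}-5,7-bis(methoxymethoxy)-6-(3-methylbut-2-en-1-yl)-2,3-dihydro-4H-chromen-4-ylidene}-N-methylmethanaminium trifluoromethanesulfonate | CC(C)=CCc1cc([C@H]2CC(=[N+](C)C)c3c(cc(OCOC)c(CC=C(C)C)c3OCOC)O2)cc(CC=C(C)C)c1OC(=O)OC(C)(C)C.[O-]S(=O)(=O)C(F)(F)F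
F3 | step 9 | methyl (2E)-3-{4-[(tert-butoxycarbonyl)oxy]-3,5-bis(3-methylbut-2-en-1-yl)phenyl}prop-2-enoate | CC(C)=CCc1cc(/C=C/C(=O)OC)cc(CC=C(C)C)c1OC(=O)OC(C)(C)C
F4 | step 9 | methyl (3S)-3-{4-[(tert-butoxycarbonyl)oxy]-3,5-bis(3-methylbut-2-en-1-yl)phenyl}-3-(4,4,5,5-tetramethyl-1,3,2-dioxaborolan-2-yl)propanoate | CC(C)=CCc1cc([C@@H](B2OC(C)(C)C(C)(C)O2)CC(=O)OC)cc(CC=C(C)C)c1OC(=O)OC(C)(C)C
F5 | step 9 | methyl (3S)-3-{4-[(tert-butoxycarbonyl)oxy]-3,5-bis(3-methylbut-2-en-1-yl)phenyl}-3-hydroxypropanoate | CC(C)=CCc1cc([C@@H](O)CC(=O)OC)cc(CC=C(C)C)c1OC(=O)OC(C)(C)C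
F6 | step 9 | methyl (3R)-3-[3,5-bis(methoxymethoxy)-4-(3-methylbut-2-en-1-yl)phenoxy]-3-{4-[(tert-butoxycarbonyl)oxy]-3,5-bis(3-methylbut-2-en-1-yl)phenyl}propanoate | CC(C)=CCc1cc([C@H](Oc2cc(OCOC)c(CC=C(C)C)c(OCOC)c2)CC(=O)OC)cc(CC=C(C)C)c1OC(=O)OC(C)(C)C
F7 | step 13 | 4-[(2R)-6-(3-methylbut-2-en-1-yl)-4-oxo-5,7-bis(trimethylsilyloxy)-3,4-dihydro-2H-chromen-2-yl]-2,6-bis(3-methylbut-2-en-1-yl)phenyl trimethylsilyl carbonate | CC(C)=CCc1cc([C@H]2CC(=O)c3c(cc(O[Si](C)(C)C)c(CC=C(C)C)c3O[Si](C)(C)C)O2)cc(CC=C(C)C)c1OC(=O)O[Si](C)(C)C
F0 | step 11 | none | none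
F8 | step 5 | 2,6-dibromo-4-iodophenol | Oc1c(Br)cc(I)cc1Br
F9 | step 5 | methyl (2E)-3-(3,5-dibromo-4-hydroxyphenyl)prop-2-enoate | COC(=O)/C=C/c1cc(Br)c(O)c(Br)c1
A1 | alternative 1 | (2R)-5-hydroxy-7-(methoxymethoxy)-2-[4-(methoxymethoxy)-3,5-bis(3-methylbut-2-en-1-yl)phenyl]-6-(3-methylbut-2-en-1-yl)-2,3-dihydro-4H-chromen-4-one | COCOc1c(CC=C(C)C)cc([C@H]2CC(=O)c3c(cc(OCOC)c(CC=C(C)C)c3O)O2)cc1CC=C(C)C
A2 | alternative 1 | (2R)-2-[3,5-dibromo-4-(methoxymethoxy)phenyl]-5-hydroxy-6-iodo-7-(methoxymethoxy)-2,3-dihydro-4H-chromen-4-one | COCOc1c(Br)cc([C@H]2CC(=O)c3c(cc(OCOC)c(I)c3O)O2)cc1Br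
A3 | alternative 1 | tributyl(3-methylbut-2-en-1-yl)stannane | CCCC[Sn](CCCC)(CCCC)CC=C(C)C
A4 | alternative 2 | (2R)-5,7-bis(tert-butyldimethylsilyloxy)-2-[4-(tert-butyldimethylsilyloxy)-3,5-bis(3-methylbut-2-en-1-yl)phenyl]-6-(3-methylbut-2-en-1-yl)-2,3-dihydro-4H-chromen-4-one | CC(C)=CCc1cc([C@H]2CC(=O)c3c(cc(O[Si](C)(C)C(C)(C)C)c(CC=C(C)C)c3O[Si](C)(C)C(C)(C)C)O2)cc(CC=C(C)C)c1O[Si](C)(C)C(C)(C)C
A5 | alternative 2 | 1-{2,4-bis(tert-butyldimethylsilyloxy)-6-({4-(tert-butyldimethylsilyloxy)-3,5-bis(3-methylbut-2-en-1-yl)phenyl}methoxy)-3-(3-methylbut-2-en-1-yl)phenyl}-2-diazoethan-1-one | [N-]=[N+]=CC(=O)c1c(OCc2cc(CC=C(C)C)c(O[Si](C)(C)C(C)(C)C)c(CC=C(C)C)c2)cc(O[Si](C)(C)C(C)(C)C)c(CC=C(C)C)c1O[Si](C)(C)C(C)(C)C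
A6 | alternative 3 | (2R)-5,7-dihydroxy-2-[4-(methoxymethoxy)-3,5-bis(3-methylbut-2-en-1-yl)phenyl]-6-(3-methylbut-2-en-1-yl)-2,3-dihydro-4H-chromen-4-one | CC(C)=CCc1cc([C@H]2CC(=O)c3c(cc(O)c(CC=C(C)C)c3O)O2)cc(CC=C(C)C)c1OCOC
A7 | alternative 3 | methyl 4-{(2R)-2-[4-(methoxymethoxy)-3,5-bis(3-methylbut-2-en-1-yl)phenyl]-4-oxo-3,4-dihydro-2H-pyran-6-yl}-2-(3-methylbut-2-en-1-yl)-3-oxobutanoate (mixture of epimers at C2 of the butanoate) | COC(=O)C(CC=C(C)C)C(=O)CC1=CC(=O)C[C@H](c2cc(CC=C(C)C)c(OCOC)c(CC=C(C)C)c2)O1
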